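**Retrosynthetic overview**
1. Target 34 ⇐ deprotection and oxidation of diaryl carbinol 31 ⇐ aryllithium from bromide 27 plus aldehyde 29, so the benzoyl group is installed last, at C8.
2. 27 ⇐ double methylenation of 1,5-diketone 26 ⇐ thioester 25 ⇐ Michael adduct 24.
3. Key C–C bond (side-chain methine to CH2CH2COMe): intermolecular Evans titanium-enolate Michael addition of imide 21 to methyl vinyl ketone 22, which sets the side-chain R centre.
4. 21 ⇐ chromanol propanoate 13 ⇐ Jacobsen epoxidation and hydrogenolysis of chromene acrylate 11 (sets 3R) ⇐ chromene aldehyde 8.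
5. Ring order: the benzene ring comes from 2,4,6-trihydroxybenzaldehyde 1; the pyran ring is built in step 5 and oxygenated in steps 8–9; the 3-hydroxyphenyl ring arrives intact.

Assumption: CIP analysis of the given SMILES gives 3R at the chromanol carbon and R at the side-chain methine; every structure below is drawn for that isomer.

**Route**

Step 1
Reactants: 1 2,4,6-trihydroxybenzaldehyde
Product: 2 2-hydroxy-4,6-bis(methoxymethoxy)benzaldehyde
Conditions: MOMCl (2.1 equiv), EtN(iPr)2, CH2Cl2, 0 °C → rt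
Reagents that add atoms: chloromethyl methyl ether COCCl
Why: Williamson-type O-alkylation stops at the bis-MOM ether because the last hydroxyl is deactivated by its hydrogen bond to the formyl group.

Step 2
Reactants: 2 2-hydroxy-4,6-bis(methoxymethoxy)benzaldehyde
Product: 3 2-(benzyloxy)-4,6-bis(methoxymethoxy)benzaldehyde
Conditions: BnBr, K2CO3, DMF, 60 °C
Reagents that add atoms: benzyl bromide BrCc1ccccc1
Why: Williamson etherification of the chelated phenol under forcing carbonate conditions installs the benzyl group that marks the future 7-oxygen.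

Step 3
Reactants: 3 2-(benzyloxy)-4,6-bis(methoxymethoxy)benzaldehyde
Product: 4 2-(benzyloxy)-4,6-dihydroxybenzaldehyde
Conditions: 3 M HCl, MeOH, 50 °C
Reagents that add atoms: none
Why: Acid-catalysed acetal exchange (MOM cleavage) frees both MOM-protected phenols while the benzyl ether is stable to dilute acid.

Step 4
Reactants: 4 2-(benzyloxy)-4,6-dihydroxybenzaldehyde; 5 3-chloro-3-methylbut-1-yne
Product: 6 2-(benzyloxy)-6-hydroxy-4-[(2-methylbut-3-yn-2-yl)oxy]benzaldehyde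
Conditions: K2CO3, KI (cat.), CuI (cat.), acetone, reflux
Reagents that add atoms: none
Why: Copper-assisted Williamson-type propargylation occurs at the non-chelated, more acidic 4-hydroxyl and leaves the hydrogen-bonded 6-hydroxyl untouched.

Step 5
Reactants: 6 2-(benzyloxy)-6-hydroxy-4-[(2-methylbut-3-yn-2-yl)oxy]benzaldehyde
Product: 7 7-(benzyloxy)-5-hydroxy-2,2-dimethyl-2H-chromene-6-carbaldehyde
Conditions: PhNEt2, 180 °C
Reagents that add atoms: none
Why: A thermal aromatic propargyl Claisen rearrangement, 1,5-hydrogen shift and oxa-6π electrocyclisation build the pyran ring on the carbon next to the chelated hydroxyl, which is favoured by hydrogen-bond-induced bond fixation and by the smaller flanking group.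

Step 6
Reactants: 7 7-(benzyloxy)-5-hydroxy-2,2-dimethyl-2H-chromene-6-carbaldehyde
Product: 8 7-(benzyloxy)-5-methoxy-2,2-dimethyl-2H-chromene-6-carbaldehyde
Conditions: MeI, K2CO3, DMF, 40 °C
Reagents that add atoms: iodomethane CI
Why: Williamson methylation of the remaining chelated phenol installs the 5-methoxy group of the target.

Step 7
Reactants: 8 7-(benzyloxy)-5-methoxy-2,2-dimethyl-2H-chromene-6-carbaldehyde; 9 triethyl phosphonoacetate
Product: 11 ethyl (E)-3-[7-(benzyloxy)-5-methoxy-2,2-dimethyl-2H-chromen-6-yl]prop-2-enoate, via sodium phosphonate carbanion 10 (not isolated)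
Conditions: 9, NaH, THF, 0 °C; then 8, 0 °C → reflux
Reagents that add atoms: sodium hydride [Na+].[H-] (sodium in 10 only)
Why: Horner–Wadsworth–Emmons olefination of the hindered aryl aldehyde gives the E-acrylate, which supplies the three-carbon arm and tempers the electron-rich chromene for the epoxidation.

Step 8
Reactants: 11 ethyl (E)-3-[7-(benzyloxy)-5-methoxy-2,2-dimethyl-2H-chromen-6-yl]prop-2-enoate
Product: 12 ethyl (E)-3-[(3R,4R)-7-(benzyloxy)-3,4-epoxy-5-methoxy-2,2-dimethylchroman-6-yl]prop-2-enoate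
Conditions: [(R,R)-N,N'-bis(3,5-di-tert-butylsalicylidene)cyclohexane-1,2-diaminato]MnCl (5 mol %), 4-phenylpyridine N-oxide, aq. NaOCl (pH 11.3), CH2Cl2, 0 °C; crude product used at once
Reagents that add atoms: sodium hypochlorite [Na+].[O-]Cl
Why: Jacobsen–Katsuki epoxidation is selective for the electron-rich cis-alkene of the chromene over the trans-acrylate, and the (R,R)-catalyst gives the (3R,4R)-epoxide, fixing C3 as R.

Step 9
Reactants: 12 ethyl (E)-3-[(3R,4R)-7-(benzyloxy)-3,4-epoxy-5-methoxy-2,2-dimethylchroman-6-yl]prop-2-enoate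
Product: 13 ethyl 3-[(3R)-3,7-dihydroxy-5-methoxy-2,2-dimethylchroman-6-yl]propanoate
Conditions: H2 (1 atm), 10% Pd/C, NaHCO3, EtOAc/EtOH, rt
Reagents that add atoms: none
Why: Catalytic hydrogenation saturates the acrylate, removes the benzyl ether and cleaves only the benzylic C4–O bond of the epoxide (hydrogenolysis), so the C3–O bond and its R configuration are retained.

Step 10
Reactants: 13 ethyl 3-[(3R)-3,7-dihydroxy-5-methoxy-2,2-dimethylchroman-6-yl]propanoate
Product: 14 ethyl 3-[(3R)-7-(allyloxy)-3-hydroxy-5-methoxy-2,2-dimethylchroman-6-yl]propanoate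
Conditions: allyl bromide, K2CO3, acetone/EtOH, 50 °C
Reagents that add atoms: allyl bromide C=CCBr
Why: Williamson allylation occurs only at the phenol and not at the hindered secondary alcohol, giving a protecting group that survives TiCl4 and organolithium steps and is later removed with zerovalent palladium.

Step 11
Reactants: 14 ethyl 3-[(3R)-7-(allyloxy)-3-hydroxy-5-methoxy-2,2-dimethylchroman-6-yl]propanoate
Product: 15 ethyl 3-[(3R)-7-(allyloxy)-3-(tert-butyldimethylsilyloxy)-5-methoxy-2,2-dimethylchroman-6-yl]propanoate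
Conditions: TBSOTf, 2,6-lutidine, CH2Cl2, –20 → 0 °C
Reagents that add atoms: tert-butyldimethylsilyl trifluoromethanesulfonate CC(C)(C)[Si](C)(C)OS(=O)(=O)C(F)(F)F
Why: Silylation with the reactive triflate protects the hindered secondary alcohol as a TBS ether that is stable to the later basic, Lewis acidic and organometallic conditions.

Step 12
Reactants: 15 ethyl 3-[(3R)-7-(allyloxy)-3-(tert-butyldimethylsilyloxy)-5-methoxy-2,2-dimethylchroman-6-yl]propanoate
Product: 16 ethyl 3-[(3R)-7-(allyloxy)-8-bromo-3-(tert-butyldimethylsilyloxy)-5-methoxy-2,2-dimethylchroman-6-yl]propanoate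
Conditions: NBS (1.02 equiv), MeCN, 0 °C, dark
Reagents that add atoms: N-bromosuccinimide O=C1CCC(=O)N1Br
Why: Electrophilic aromatic bromination of the trialkoxybenzene occurs at C8, the only unsubstituted ring position, and installs the handle for the late benzoylation.

Step 13
Reactants: 16 ethyl 3-[(3R)-7-(allyloxy)-8-bromo-3-(tert-butyldimethylsilyloxy)-5-methoxy-2,2-dimethylchroman-6-yl]propanoate
Product: 17 3-[(3R)-7-(allyloxy)-8-bromo-3-(tert-butyldimethylsilyloxy)-5-methoxy-2,2-dimethylchroman-6-yl]propanoic acid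
Conditions: LiOH, THF/MeOH/H2O, rt; then 1 M HCl to pH 3
Reagents that add atoms: lithium hydroxide [Li+].[OH-]
Why: Saponification of the ethyl ester gives the acid without touching the silyl ether, the allyl ether or the aryl bromide.

Step 14
Reactants: 17 3-[(3R)-7-(allyloxy)-8-bromo-3-(tert-butyldimethylsilyloxy)-5-methoxy-2,2-dimethylchroman-6-yl]propanoic acid; 18 (R)-4-benzyloxazolidin-2-one
Product: 21 (4R)-4-benzyl-3-{3-[(3R)-7-(allyloxy)-8-bromo-3-(tert-butyldimethylsilyloxy)-5-methoxy-2,2-dimethylchroman-6-yl]propanoyl}oxazolidin-2-one, via mixed pivalic anhydride 19 (not isolated), via lithium oxazolidinide 20 (not isolated)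
Conditions: 17, PivCl, Et3N, THF, –20 °C; then 18 pre-treated with n-BuLi (THF, –78 °C), –78 → 0 °C
Reagents that add atoms: pivaloyl chloride CC(C)(C)C(=O)Cl (acyl group in 19 only); n-butyllithium [Li]CCCC (lithium in 20 only)
Why: N-Acylation of the lithiated Evans oxazolidinone by the mixed anhydride occurs at the less hindered carbonyl and attaches the (R)-auxiliary.

Step 15
Reactants: 21 (4R)-4-benzyl-3-{3-[(3R)-7-(allyloxy)-8-bromo-3-(tert-butyldimethylsilyloxy)-5-methoxy-2,2-dimethylchroman-6-yl]propanoyl}oxazolidin-2-one; 22 methyl vinyl ketone (but-3-en-2-one)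
Product: 24 (4R)-4-benzyl-3-[(2R)-2-{[(3R)-7-(allyloxy)-8-bromo-3-(tert-butyldimethylsilyloxy)-5-methoxy-2,2-dimethylchroman-6-yl]methyl}-5-oxohexanoyl]oxazolidin-2-one, via chlorotitanium Z-enolate 23 (not isolated)
Conditions: TiCl4 (1.05 equiv), EtN(iPr)2 (1.1 equiv), CH2Cl2, 0 °C, 1 h; then freshly distilled 22 (2 equiv), –78 → 0 °C; H2O
Reagents that add atoms: titanium tetrachloride Cl[Ti](Cl)(Cl)Cl (TiCl3 unit in 23 only)
Why: In this Evans asymmetric Michael addition the chelated Z-chlorotitanium enolate adds 1,4 to the enone on the face opposite the benzyl group of the (R)-auxiliary, which sets the side-chain stereocentre as R.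

Step 16
Reactants: 24 (4R)-4-benzyl-3-[(2R)-2-{[(3R)-7-(allyloxy)-8-bromo-3-(tert-butyldimethylsilyloxy)-5-methoxy-2,2-dimethylchroman-6-yl]methyl}-5-oxohexanoyl]oxazolidin-2-one
Product: 25 S-ethyl (2R)-2-{[(3R)-7-(allyloxy)-8-bromo-3-(tert-butyldimethylsilyloxy)-5-methoxy-2,2-dimethylchroman-6-yl]methyl}-5-oxohexanethioate
Conditions: EtSH (3 equiv), n-BuLi (2.5 equiv), THF, 0 °C; H2O
Reagents that add atoms: ethanethiol CCS (used as its lithium salt)
Why: Thiolate transacylation cleaves the exocyclic imide carbonyl selectively and releases the auxiliary without epimerising the α-centre, because lithium ethanethiolate is only weakly basic.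

Step 17
Reactants: 25 S-ethyl (2R)-2-{[(3R)-7-(allyloxy)-8-bromo-3-(tert-butyldimethylsilyloxy)-5-methoxy-2,2-dimethylchroman-6-yl]methyl}-5-oxohexanethioate
Product: 26 (3R)-3-{[(3R)-7-(allyloxy)-8-bromo-3-(tert-butyldimethylsilyloxy)-5-methoxy-2,2-dimethylchroman-6-yl]methyl}heptane-2,6-dione
Conditions: Me2CuLi (from CuI and MeLi, 2.5 equiv), Et2O, –78 °C; aq. NH4Cl
Reagents that add atoms: lithium dimethylcuprate [Li+].C[Cu-]C
Why: Acyl substitution of the thioester by the Gilman cuprate stops at the methyl ketone, and at –78 °C the existing ketone, the aryl bromide and the α-stereocentre are untouched.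

Step 18
Reactants: 26 (3R)-3-{[(3R)-7-(allyloxy)-8-bromo-3-(tert-butyldimethylsilyloxy)-5-methoxy-2,2-dimethylchroman-6-yl]methyl}heptane-2,6-dione
Product: 27 (3R)-7-(allyloxy)-8-bromo-3-(tert-butyldimethylsilyloxy)-5-methoxy-2,2-dimethyl-6-[(2R)-5-methyl-2-(prop-1-en-2-yl)hex-5-en-1-yl]chromane
Conditions: Cp2TiMe2 (4 equiv), toluene/THF, 65 °C, dark
Reagents that add atoms: dimethyltitanocene C[Ti](C)(C1C=CC=C1)C1C=CC=C1
Why: Petasis methylenation converts both ketones into 1,1-disubstituted alkenes through non-basic titanium methylidene chemistry, which avoids epimerisation of the α-stereocentre and intramolecular aldol condensation of the 1,5-diketone.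

Step 19
Reactants: 28 3-hydroxybenzaldehyde
Product: 29 3-(tert-butyldimethylsilyloxy)benzaldehyde
Conditions: TBSCl, imidazole, CH2Cl2, rt
Reagents that add atoms: tert-butyldimethylsilyl chloride CC(C)(C)[Si](C)(C)Cl
Why: Silylation of the phenol masks the acidic hydroxyl of the aldehyde partner as a TBS ether.

Step 20
Reactants: 27 (3R)-7-(allyloxy)-8-bromo-3-(tert-butyldimethylsilyloxy)-5-methoxy-2,2-dimethyl-6-[(2R)-5-methyl-2-(prop-1-en-2-yl)hex-5-en-1-yl]chromane; 29 3-(tert-butyldimethylsilyloxy)benzaldehyde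
Product: 31 {(3R)-7-(allyloxy)-3-(tert-butyldimethylsilyloxy)-5-methoxy-2,2-dimethyl-6-[(2R)-5-methyl-2-(prop-1-en-2-yl)hex-5-en-1-yl]chroman-8-yl}[3-(tert-butyldimethylsilyloxy)phenyl]methanol (both carbinol epimers), via aryllithium 30 (not isolated)
Conditions: 27, n-BuLi (1.1 equiv), THF, –78 °C, 10 min; then 29, –78 °C; H2O
Reagents that add atoms: n-butyllithium [Li]CCCC (lithium in 30 only)
Why: Bromine–lithium exchange at –78 °C is faster than any deprotonation, and 1,2-addition of the 2,6-dioxygenated aryllithium to the aldehyde joins the second aryl ring as a carbinol whose new stereocentre is erased in the next step.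

Step 21
Reactants: 31 {(3R)-7-(allyloxy)-3-(tert-butyldimethylsilyloxy)-5-methoxy-2,2-dimethyl-6-[(2R)-5-methyl-2-(prop-1-en-2-yl)hex-5-en-1-yl]chroman-8-yl}[3-(tert-butyldimethylsilyloxy)phenyl]methanol
Product: 32 {(3R)-7-(allyloxy)-3-(tert-butyldimethylsilyloxy)-5-methoxy-2,2-dimethyl-6-[(2R)-5-methyl-2-(prop-1-en-2-yl)hex-5-en-1-yl]chroman-8-yl}[3-(tert-butyldimethylsilyloxy)phenyl]methanone
Conditions: Dess–Martin periodinane (1.5 equiv), CH2Cl2, rt
Reagents that add atoms: none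
Why: Dess–Martin oxidation of the secondary benzylic alcohol gives the benzophenone under near-neutral conditions that spare the alkenes and silyl ethers.

Step 22
Reactants: 32 {(3R)-7-(allyloxy)-3-(tert-butyldimethylsilyloxy)-5-methoxy-2,2-dimethyl-6-[(2R)-5-methyl-2-(prop-1-en-2-yl)hex-5-en-1-yl]chroman-8-yl}[3-(tert-butyldimethylsilyloxy)phenyl]methanone
Product: 33 {(3R)-3-(tert-butyldimethylsilyloxy)-7-hydroxy-5-methoxy-2,2-dimethyl-6-[(2R)-5-methyl-2-(prop-1-en-2-yl)hex-5-en-1-yl]chroman-8-yl}[3-(tert-butyldimethylsilyloxy)phenyl]methanone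
Conditions: Pd(PPh3)4 (5 mol %), morpholine, THF, rt
Reagents that add atoms: none
Why: Tsuji–Trost deallylation with zerovalent palladium transfers the allyl group to morpholine and frees the phenol without affecting the unactivated alkenes.

Step 23
Reactants: 33 {(3R)-3-(tert-butyldimethylsilyloxy)-7-hydroxy-5-methoxy-2,2-dimethyl-6-[(2R)-5-methyl-2-(prop-1-en-2-yl)hex-5-en-1-yl]chroman-8-yl}[3-(tert-butyldimethylsilyloxy)phenyl]methanone
Product: 34 {(3R)-3,7-dihydroxy-5-methoxy-2,2-dimethyl-6-[(2R)-5-methyl-2-(prop-1-en-2-yl)hex-5-en-1-yl]chroman-8-yl}(3-hydroxyphenyl)methanone (CNP0307300.2)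
Conditions: TBAF (3 equiv), THF, 0 → 40 °C; H2O
Reagents that add atoms: none
Why: Fluoride-mediated desilylation removes the aryl and the hindered secondary TBS ethers under non-acidic conditions that leave the acid-sensitive isopropenyl groups and both stereocentres untouched.

**Compound list**
1 | 2,4,6-trihydroxybenzaldehyde | O=Cc1c(O)cc(O)cc1O | starting material
2 | 2-hydroxy-4,6-bis(methoxymethoxy)benzaldehyde | O=Cc1c(O)cc(OCOC)cc1OCOC | intermediate
3 | 2-(benzyloxy)-4,6-bis(methoxymethoxy)benzaldehyde | O=Cc1c(OCc2ccccc2)cc(OCOC)cc1OCOC | intermediate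
4 | 2-(benzyloxy)-4,6-dihydroxybenzaldehyde | O=Cc1c(OCc2ccccc2)cc(O)cc1O | intermediate
5 | 3-chloro-3-methylbut-1-yne | C#CC(C)(C)Cl | starting material
6 | 2-(benzyloxy)-6-hydroxy-4-[(2-methylbut-3-yn-2-yl)oxy]benzaldehyde | O=Cc1c(OCc2ccccc2)cc(OC(C)(C)C#C)cc1O | intermediate
7 | 7-(benzyloxy)-5-hydroxy-2,2-dimethyl-2H-chromene-6-carbaldehyde | O=Cc1c(O)c2C=CC(C)(C)Oc2cc1OCc1ccccc1 | intermediate
8 | 7-(benzyloxy)-5-methoxy-2,2-dimethyl-2H-chromene-6-carbaldehyde | O=Cc1c(OC)c2C=CC(C)(C)Oc2cc1OCc1ccccc1 | intermediate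
9 | triethyl phosphonoacetate | CCOC(=O)CP(=O)(OCC)OCC | starting material
10 | sodium salt of triethyl phosphonoacetate (not isolated) | CCOC(=O)[CH-]P(=O)(OCC)OCC.[Na+] | intermediate
11 | ethyl (E)-3-[7-(benzyloxy)-5-methoxy-2,2-dimethyl-2H-chromen-6-yl]prop-2-enoate | CCOC(=O)/C=C/c1c(OC)c2C=CC(C)(C)Oc2cc1OCc1ccccc1 | intermediate
12 | ethyl (E)-3-[(3R,4R)-7-(benzyloxy)-3,4-epoxy-5-methoxy-2,2-dimethylchroman-6-yl]prop-2-enoate | CCOC(=O)/C=C/c1c(OCc4ccccc4)cc2c(c1OC)[C@H]3O[C@H]3C(C)(C)O2 | intermediate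
13 | ethyl 3-[(3R)-3,7-dihydroxy-5-methoxy-2,2-dimethylchroman-6-yl]propanoate | CCOC(=O)CCc1c(O)cc2c(c1OC)C[C@@H](O)C(C)(C)O2 | intermediate
14 | ethyl 3-[(3R)-7-(allyloxy)-3-hydroxy-5-methoxy-2,2-dimethylchroman-6-yl]propanoate | CCOC(=O)CCc1c(OCC=C)cc2c(c1OC)C[C@@H](O)C(C)(C)O2 | intermediate
15 | ethyl 3-[(3R)-7-(allyloxy)-3-(tert-butyldimethylsilyloxy)-5-methoxy-2,2-dimethylchroman-6-yl]propanoate | CCOC(=O)CCc1c(OCC=C)cc2c(c1OC)C[C@@H](O[Si](C)(C)C(C)(C)C)C(C)(C)O2 | intermediate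
16 | ethyl 3-[(3R)-7-(allyloxy)-8-bromo-3-(tert-butyldimethylsilyloxy)-5-methoxy-2,2-dimethylchroman-6-yl]propanoate | CCOC(=O)CCc1c(OCC=C)c(Br)c2c(c1OC)C[C@@H](O[Si](C)(C)C(C)(C)C)C(C)(C)O2 | intermediate
17 | 3-[(3R)-7-(allyloxy)-8-bromo-3-(tert-butyldimethylsilyloxy)-5-methoxy-2,2-dimethylchroman-6-yl]propanoic acid | OC(=O)CCc1c(OCC=C)c(Br)c2c(c1OC)C[C@@H](O[Si](C)(C)C(C)(C)C)C(C)(C)O2 | intermediate
18 | (R)-4-benzyloxazolidin-2-one | O=C1N[C@H](Cc2ccccc2)CO1 | starting material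
19 | mixed pivalic anhydride of acid 17 (not isolated) | CC(C)(C)C(=O)OC(=O)CCc1c(OCC=C)c(Br)c2c(c1OC)C[C@@H](O[Si](C)(C)C(C)(C)C)C(C)(C)O2 | intermediate
20 | lithium (R)-4-benzyl-2-oxooxazolidin-3-ide (not isolated) | [Li+].O=C1[N-][C@H](Cc2ccccc2)CO1 | intermediate
21 | (4R)-4-benzyl-3-{3-[(3R)-7-(allyloxy)-8-bromo-3-(tert-butyldimethylsilyloxy)-5-methoxy-2,2-dimethylchroman-6-yl]propanoyl}oxazolidin-2-one | O=C(CCc1c(OCC=C)c(Br)c2c(c1OC)C[C@@H](O[Si](C)(C)C(C)(C)C)C(C)(C)O2)N3C(=O)OC[C@H]3Cc4ccccc4 | intermediate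
22 | methyl vinyl ketone (but-3-en-2-one) | CC(=O)C=C | starting material
23 | trichlorotitanium (Z)-enolate of imide 21 (not isolated) | Cl[Ti](Cl)(Cl)O/C(=C\Cc1c(OCC=C)c(Br)c2c(c1OC)C[C@@H](O[Si](C)(C)C(C)(C)C)C(C)(C)O2)N3C(=O)OC[C@H]3Cc4ccccc4 | intermediate
24 | (4R)-4-benzyl-3-[(2R)-2-{[(3R)-7-(allyloxy)-8-bromo-3-(tert-butyldimethylsilyloxy)-5-methoxy-2,2-dimethylchroman-6-yl]methyl}-5-oxohexanoyl]oxazolidin-2-one | CC(=O)CC[C@H](Cc1c(OCC=C)c(Br)c2c(c1OC)C[C@@H](O[Si](C)(C)C(C)(C)C)C(C)(C)O2)C(=O)N3C(=O)OC[C@H]3Cc4ccccc4 | intermediate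
25 | S-ethyl (2R)-2-{[(3R)-7-(allyloxy)-8-bromo-3-(tert-butyldimethylsilyloxy)-5-methoxy-2,2-dimethylchroman-6-yl]methyl}-5-oxohexanethioate | CC(=O)CC[C@H](Cc1c(OCC=C)c(Br)c2c(c1OC)C[C@@H](O[Si](C)(C)C(C)(C)C)C(C)(C)O2)C(=O)SCC | intermediate
26 | (3R)-3-{[(3R)-7-(allyloxy)-8-bromo-3-(tert-butyldimethylsilyloxy)-5-methoxy-2,2-dimethylchroman-6-yl]methyl}heptane-2,6-dione | CC(=O)CC[C@H](Cc1c(OCC=C)c(Br)c2c(c1OC)C[C@@H](O[Si](C)(C)C(C)(C)C)C(C)(C)O2)C(C)=O | intermediate
27 | (3R)-7-(allyloxy)-8-bromo-3-(tert-butyldimethylsilyloxy)-5-methoxy-2,2-dimethyl-6-[(2R)-5-methyl-2-(prop-1-en-2-yl)hex-5-en-1-yl]chromane | C=C(C)CC[C@H](Cc1c(OCC=C)c(Br)c2c(c1OC)C[C@@H](O[Si](C)(C)C(C)(C)C)C(C)(C)O2)C(=C)C | intermediate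
28 | 3-hydroxybenzaldehyde | O=Cc1cccc(O)c1 | starting material
29 | 3-(tert-butyldimethylsilyloxy)benzaldehyde | O=Cc1cccc(O[Si](C)(C)C(C)(C)C)c1 | intermediate
30 | 8-lithio derivative of 27 (not isolated) | C=C(C)CC[C@H](Cc1c(OCC=C)c([Li])c2c(c1OC)C[C@@H](O[Si](C)(C)C(C)(C)C)C(C)(C)O2)C(=C)C | intermediate
31 | {(3R)-7-(allyloxy)-3-(tert-butyldimethylsilyloxy)-5-methoxy-2,2-dimethyl-6-[(2R)-5-methyl-2-(prop-1-en-2-yl)hex-5-en-1-yl]chroman-8-yl}[3-(tert-butyldimethylsilyloxy)phenyl]methanol (both carbinol epimers) | C=C(C)CC[C@H](Cc1c(OCC=C)c(C(O)c3cccc(O[Si](C)(C)C(C)(C)C)c3)c2c(c1OC)C[C@@H](O[Si](C)(C)C(C)(C)C)C(C)(C)O2)C(=C)C | intermediate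
32 | {(3R)-7-(allyloxy)-3-(tert-butyldimethylsilyloxy)-5-methoxy-2,2-dimethyl-6-[(2R)-5-methyl-2-(prop-1-en-2-yl)hex-5-en-1-yl]chroman-8-yl}[3-(tert-butyldimethylsilyloxy)phenyl]methanone | C=C(C)CC[C@H](Cc1c(OCC=C)c(C(=O)c3cccc(O[Si](C)(C)C(C)(C)C)c3)c2c(c1OC)C[C@@H](O[Si](C)(C)C(C)(C)C)C(C)(C)O2)C(=C)C | intermediate
33 | {(3R)-3-(tert-butyldimethylsilyloxy)-7-hydroxy-5-methoxy-2,2-dimethyl-6-[(2R)-5-methyl-2-(prop-1-en-2-yl)hex-5-en-1-yl]chroman-8-yl}[3-(tert-butyldimethylsilyloxy)phenyl]methanone | C=C(C)CC[C@H](Cc1c(O)c(C(=O)c3cccc(O[Si](C)(C)C(C)(C)C)c3)c2c(c1OC)C[C@@H](O[Si](C)(C)C(C)(C)C)C(C)(C)O2)C(=C)C | intermediate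
34 | {(3R)-3,7-dihydroxy-5-methoxy-2,2-dimethyl-6-[(2R)-5-methyl-2-(prop-1-en-2-yl)hex-5-en-1-yl]chroman-8-yl}(3-hydroxyphenyl)methanone | C=C(C)CC[C@H](Cc1c(O)c(C(=O)c2cccc(O)c2)c2c(c1OC)C[C@@H](O)C(C)(C)O2)C(=C)C | target

**Step count and risks**
Total step count: 23. Longest linear sequence: 22 steps (steps 1–18 and 20–23 from compound 1); step 19 is a one-step branch.

The three steps most likely to fail:

Step 8 (Jacobsen epoxidation). The epoxide of a 5,7-dioxygenated chromene is acid-labile and may open or rearrange before it is reduced, and the enantioselectivity on this crowded chromene is not guaranteed. The fallback sets out from 11 and comes back at 13, and it sets C3 by ketone reduction instead of epoxidation. Compound 11 is epoxidised without a chiral catalyst (mCPBA, NaHCO3, CH2Cl2, 0 °C) to the racemic epoxide F1. Its lability is then used deliberately: ZnI2 in the same flask triggers a Meinwald rearrangement (1,2-hydride shift from C3 to the benzylic cation) to the chroman-3-one F2. Reduction of F2 with catecholborane and (S)-Me-CBS oxazaborolidine ((S)-1-methyl-3,3-diphenyltetrahydro-1H,3H-pyrrolo[1,2-c][1,3,2]oxazaborole) in toluene at –78 °C gives the (3R)-alcohol F3, with the CMe2–O carbon acting as the large group. Hydrogenation of F3 (H2, Pd/C, EtOAc) saturates the acrylate and removes the benzyl group to give 13.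

Step 15 (Michael addition). The polyether substrate may bind TiCl4 unproductively, and methyl vinyl ketone can polymerise under Lewis acid. The fallback sets out from 16 and comes back at 26, keeping a Michael addition to methyl vinyl ketone but with enamine catalysis instead of an auxiliary. Ester 16 is reduced with iBu2AlH (CH2Cl2, –78 °C) to the aldehyde F4. F4 is added to methyl vinyl ketone with (R)-2-[methoxy(diphenyl)methyl]pyrrolidine (5 mol %) and ethyl 3,4-dihydroxybenzoate (20 mol %) at 4 °C to give the (2R)-keto aldehyde F5; the (R)-catalyst is chosen by analogy with the known facial preference of diarylprolinol ethers, and the configuration would be confirmed by correlation with 26 from the main route. MeTi(OiPr)3 (THF, –40 °C) then adds chemoselectively to the aldehyde in the presence of the ketone to give the hydroxy ketone F6, and Dess–Martin oxidation of F6 gives diketone 26.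

Step 18 (double methylenation). The 1,5-diketone can undergo intramolecular aldol condensation, or the α-centre can epimerise, if the titanium reagent is sluggish. The fallback sets out from 24 and comes back at 27; it never forms the diketone and makes the second isopropenyl group by cross-coupling instead of carbonyl olefination. Wittig methylenation of the unhindered methyl ketone of 24 (Ph3P=CH2 from Ph3PCH3Br and KHMDS, 1.2 equiv, THF, –78 → 0 °C) gives the alkene imide F7. LiSEt (THF, 0 °C) converts F7 into the thioester F8, and Me2CuLi (Et2O, –78 °C) gives the methyl ketone F9. Kinetic enolisation of F9 on the methyl side (KHMDS, THF, –78 °C) and trapping with PhNTf2 gives the alkenyl triflate F10, which couples with Me2CuLi (THF, –15 °C) to give 27.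

**Further compounds**
F1 | step 8 | racemic ethyl (E)-3-[7-(benzyloxy)-3,4-epoxy-5-methoxy-2,2-dimethylchroman-6-yl]prop-2-enoate | CCOC(=O)/C=C/c1c(OCc4ccccc4)cc2c(c1OC)C3OC3C(C)(C)O2
F2 | step 8 | ethyl (E)-3-[7-(benzyloxy)-5-methoxy-2,2-dimethyl-3-oxochroman-6-yl]prop-2-enoate | CCOC(=O)/C=C/c1c(OCc4ccccc4)cc2c(c1OC)CC(=O)C(C)(C)O2
F3 | step 8 | ethyl (E)-3-[(3R)-7-(benzyloxy)-3-hydroxy-5-methoxy-2,2-dimethylchroman-6-yl]prop-2-enoate | CCOC(=O)/C=C/c1c(OCc4ccccc4)cc2c(c1OC)C[C@@H](O)C(C)(C)O2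
F4 | step 15 | 3-[(3R)-7-(allyloxy)-8-bromo-3-(tert-butyldimethylsilyloxy)-5-methoxy-2,2-dimethylchroman-6-yl]propanal | O=CCCc1c(OCC=C)c(Br)c2c(c1OC)C[C@@H](O[Si](C)(C)C(C)(C)C)C(C)(C)O2
F5 | step 15 | (2R)-2-{[(3R)-7-(allyloxy)-8-bromo-3-(tert-butyldimethylsilyloxy)-5-methoxy-2,2-dimethylchroman-6-yl]methyl}-5-oxohexanal | CC(=O)CC[C@H](Cc1c(OCC=C)c(Br)c2c(c1OC)C[C@@H](O[Si](C)(C)C(C)(C)C)C(C)(C)O2)C=O
F6 | step 15 | (5R)-5-{[(3R)-7-(allyloxy)-8-bromo-3-(tert-butyldimethylsilyloxy)-5-methoxy-2,2-dimethylchroman-6-yl]methyl}-6-hydroxyheptan-2-one (both carbinol epimers) | CC(=O)CC[C@H](Cc1c(OCC=C)c(Br)c2c(c1OC)C[C@@H](O[Si](C)(C)C(C)(C)C)C(C)(C)O2)C(C)O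
F7 | step 18 | (4R)-4-benzyl-3-[(2R)-2-{[(3R)-7-(allyloxy)-8-bromo-3-(tert-butyldimethylsilyloxy)-5-methoxy-2,2-dimethylchroman-6-yl]methyl}-5-methylhex-5-enoyl]oxazolidin-2-one | C=C(C)CC[C@H](Cc1c(OCC=C)c(Br)c2c(c1OC)C[C@@H](O[Si](C)(C)C(C)(C)C)C(C)(C)O2)C(=O)N3C(=O)OC[C@H]3Cc4ccccc4
F8 | step 18 | S-ethyl (2R)-2-{[(3R)-7-(allyloxy)-8-bromo-3-(tert-butyldimethylsilyloxy)-5-methoxy-2,2-dimethylchroman-6-yl]methyl}-5-methylhex-5-enethioate | C=C(C)CC[C@H](Cc1c(OCC=C)c(Br)c2c(c1OC)C[C@@H](O[Si](C)(C)C(C)(C)C)C(C)(C)O2)C(=O)SCC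
F9 | step 18 | (3R)-3-{[(3R)-7-(allyloxy)-8-bromo-3-(tert-butyldimethylsilyloxy)-5-methoxy-2,2-dimethylchroman-6-yl]methyl}-6-methylhept-6-en-2-one | C=C(C)CC[C@H](Cc1c(OCC=C)c(Br)c2c(c1OC)C[C@@H](O[Si](C)(C)C(C)(C)C)C(C)(C)O2)C(C)=O
F10 | step 18 | (3R)-3-{[(3R)-7-(allyloxy)-8-bromo-3-(tert-butyldimethylsilyloxy)-5-methoxy-2,2-dimethylchroman-6-yl]methyl}-6-methylhepta-1,6-dien-2-yl trifluoromethanesulfonate | C=C(C)CC[C@H](Cc1c(OCC=C)c(Br)c2c(c1OC)C[C@@H](O[Si](C)(C)C(C)(C)C)C(C)(C)O2)C(=C)OS(=O)(=O)C(F)(F)F
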